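Remark: 17 and 18 are written as their 4-hydroxy enol tautomers, 5 as an E/Z mixture and 16 as the first-formed C3 epimer; C3 of 16 may epimerise or enolise without consequence.

## The problem

The target 18 is a 3-acyltetronic acid: a furan-2(5H)-one ring (O1, lactone carbon C2, C3, enolic C4, C5). It carries the 13-methyltetradecanoyl chain at C3, the enol hydroxyl at C4 and, at C5, the only stereocentre (S), which bears a free hydroxymethyl group. Closing the small ring is not the difficulty. The difficulty is the C2/C4/C1' tricarbonyl, a strong, chelating acid that is awkward to purify and is best unveiled in the last steps. C5 has no partner stereocentre that could set it, so its configuration must be bought and then shielded. Its hydrogen is α to the C4 carbonyl of the keto tautomer and β to the primary oxygen, so base threatens epimerisation and elimination once the ring exists. The iso-branched C15 chain is not a cheap reagent in activated form; it must be built by one C–C coupling and then joined to C3. The feature that opens a different plan is the 1,3-relation C1'(acyl carbon)–C3–C4–O: carbon on C3 and oxygen on the neighbouring C4 of the lactone is what a nitrile oxide leaves when it adds across a C3=C4 double bond (isoxazoline ring O–N=C1'–C3–C4). Because C3 and C4 are both trigonal in 18, the two stereocentres of such an adduct are erased later, so every diastereomer converges on one product and only the regiochemistry must be right.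

## Retrosynthesis

18 ⇒ 17. Only the O–Si bond of the primary hydroxyl is cut. The free hydroxymethyl group cannot pass through the oxidation that makes the C4 carbonyl, so it is masked as a tert-butyldiphenylsilyl ether. The ether is removed with acidic fluoride, a medium in which C5–H is safe.

17 ⇒ 16. No bond is cut; C4 goes from the enol/ketone level back to a secondary alcohol. The flat tricarbonyl becomes a β-hydroxy ketone with sp3 centres at C3 and C4, the form in which the C1'–C3–C4–O pattern is recognisable. The forward step needs a mild oxidation of a β-hydroxy ketone to a β-diketone that leaves C5 alone.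

16 ⇒ 14 (through 15). The C4 hydroxyl and the C1' carbonyl are reconnected through nitrogen (O–N and C1'=N), giving isoxazoline 14. In the forward direction, reductive N–O cleavage gives hydroxy imine 15 and water exchanges NH for O. The isoxazoline hides both polar groups in a neutral bicycle that can be chromatographed.

14 ⇒ 11 + 13. Two bonds are cut at once, C3–C1' and C4–O: the [3+2] disconnection into butenolide 11 and nitrile oxide 13. The neighbouring single cuts are weaker. Cutting C3–C1' alone (acylation) needs a finished tetronic acid and base. Cutting C3–C4 (Dieckmann) builds the ring by enolate chemistry beside C5–H. The double cut puts carbon on C3 and oxygen on C4 in one neutral step. Its precursors, a C5 butenolide without oxygen at C4 and a C15 dipole, are each far simpler than 14. The forward step must deliver O to C4 and C to C3; face selectivity is welcome but not needed.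

13 ⇒ 12 ⇒ 5 ⇒ 4 ⇒ 3 ⇒ 1 + 2. The dipole 13 is made in the flask from oxime 5 by chlorination to 12 and loss of HCl. Oxime 5 comes from aldehyde 4 and 4 from alcohol 3. The chain of 3 is cut at C11–C12 into 11-bromoundecan-1-ol 1 and isobutylmagnesium bromide 2, two bulk chemicals joined by a copper-catalysed coupling. The cut is placed so that the branch comes from the Grignard reagent and the oxygen terminus from the bromo alcohol.

11 ⇒ 10 ⇒ 9 ⇒ 8 ⇒ 6 + 7. Silyl ether 11 comes from hydroxy butenolide 10. Butenolide 10 is opened at the lactone O1–C2 bond to Z-enoate 9, and 9 is cut at C3=C4 into aldehyde 8 and ylide 7. Aldehyde 8 is the half-reduced form of commercial L-glycerate acetonide 6. The stereocentre of 6 becomes C5 of 18 without ever being a reacting centre; its secondary oxygen becomes O1 and its primary oxygen the hydroxymethyl oxygen.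

## Roads not taken

Alternative 1: the most obvious cut, O1–C2 plus C3–C4 (Dieckmann closure).
- Forward: monosilylated L-glycerate A1 is acylated on its secondary hydroxyl by the acylketene released from acyl Meldrum's acid A2. The resulting β-keto ester A3 is closed by base to 17.
- Step economy: this route is about two steps shorter than the chosen one.
- Why it is set aside: the ring-closing enolate is generated with C5–H α to the ester under attack and β to a silyloxy leaving group, so epimerisation and elimination are built into the key step. It also needs a glycerate differentiated at all three oxygens. The chosen plan never puts base near C5 once the acyl group is present.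

Alternative 2: cut C3–C1' only.
- Forward: the preformed silyl-protected tetronic acid A4 is O-acylated with 13-methyltetradecanoic acid A5 to enol ester A6, followed by a nucleophile-catalysed 4-O to C3 acyl shift (Fries type) to 17.
- Why it is set aside: the tetronic acid ring must first be built from the glycerate in steps that do nothing for the chain. The acyl shift runs through an ion pair in basic medium on a 4-acyloxybutenolide whose C5–H is vinylogously acidic. C–O and C–C formation are two separate events, whereas the cycloaddition does both at once on a ring that needs no C4 oxygen beforehand.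

Alternative 3: cut C3–C4 and O1–C2 by epoxide opening (strain release).
- Forward: the anion of β-keto ester A7 opens (R)-benzyl glycidyl ether A8 at its terminal carbon and lactonises to α-acyl-γ-butyrolactone A9.
- Why it is set aside: C4 arrives as CH2 and must be raised two oxidation levels. That requires dehydrogenation to acylbutenolide A10, nucleophilic epoxidation and isomerisation of the epoxy ketone with zerovalent palladium. In A10 the C5–H is the γ-hydrogen of an alkylidene 1,3-dicarbonyl and racemises through the 2-hydroxyfuran tautomer. The sequence is also longer. The cycloaddition delivers the C4 oxygen together with the acyl carbon and never passes through an acylbutenolide.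

Key step: step 7

## Route

Step 1
Reactants: 1 11-bromoundecan-1-ol; 2 isobutylmagnesium bromide
Product: 3 13-methyltetradecan-1-ol
Conditions: 2 (2.5 equiv), Li2CuCl4 (3 mol %), THF, −20 °C to rt; aq. NH4Cl
Reagents that add atoms: none
Why: Copper-catalysed sp3–sp3 Grignard cross-coupling (Kochi coupling); the first equivalent of 2 deprotonates the hydroxyl, and the primary bromide then couples without β-elimination.

Step 2
Reactants: 3 13-methyltetradecan-1-ol
Product: 4 13-methyltetradecanal
Conditions: TEMPO (10 mol %), PhI(OAc)2, CH2Cl2, rt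
Reagents that add atoms: none
Why: Oxoammonium-mediated oxidation of a primary alcohol stops cleanly at the aldehyde in the absence of water.

Step 3
Reactants: 4 13-methyltetradecanal
Product: 5 13-methyltetradecanal oxime
Conditions: NH2OH·HCl, NaOAc, EtOH/H2O, rt
Reagents that add atoms: hydroxylamine hydrochloride, SMILES NO.Cl
Why: Oxime condensation; the E/Z mixture is used as such because both isomers give the same hydroximoyl chloride.

Step 4
Reactants: 6 methyl (4S)-2,2-dimethyl-1,3-dioxolane-4-carboxylate; 7 methyl (triphenylphosphoranylidene)acetate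
Product: 9 methyl (2Z)-3-[(4R)-2,2-dimethyl-1,3-dioxolan-4-yl]prop-2-enoate, via (4S)-glyceraldehyde acetonide 8 (not isolated)
Conditions: i-Bu2AlH, CH2Cl2, −78 °C; then 7, MeOH, −78 °C to rt; Rochelle salt work-up
Reagents that add atoms: none
Why: Partial reduction of the α-alkoxy ester gives a stable aluminium hemiacetal that releases 8 only when methanol and the ylide are present; the Wittig olefination of α-alkoxy aldehydes in methanol favours the Z-enoate, and trapping in the flask avoids handling the epimerisable aldehyde.

Step 5
Reactants: 9 methyl (2Z)-3-[(4R)-2,2-dimethyl-1,3-dioxolan-4-yl]prop-2-enoate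
Product: 10 (5R)-5-(hydroxymethyl)furan-2(5H)-one
Conditions: H2SO4 (cat.), MeOH/H2O 9:1, rt
Reagents that add atoms: none
Why: Acetal hydrolysis followed by lactonisation of the secondary hydroxyl onto the cis ester gives the five-membered butenolide; any E-enoate cannot cyclise and is removed at this point.

Step 6
Reactants: 10 (5R)-5-(hydroxymethyl)furan-2(5H)-one
Product: 11 (5R)-5-({[tert-butyl(diphenyl)silyl]oxy}methyl)furan-2(5H)-one
Conditions: TBDPSCl, imidazole, CH2Cl2, 0 °C to rt
Reagents that add atoms: tert-butyl(chloro)diphenylsilane, SMILES CC(C)(C)[Si](Cl)(c1ccccc1)c1ccccc1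
Why: Silylation of the primary alcohol; imidazole is too weak a base to remove the γ-hydrogen of the butenolide.

Step 7
Reactants: 5 13-methyltetradecanal oxime; 11 (5R)-5-({[tert-butyl(diphenyl)silyl]oxy}methyl)furan-2(5H)-one
Product: 14 (3aS,6S,6aR)-6-({[tert-butyl(diphenyl)silyl]oxy}methyl)-3-(12-methyltridecyl)-3a,6a-dihydrofuro[3,4-d]isoxazol-4(6H)-one, via hydroximoyl chloride 12 (not isolated), via nitrile oxide 13 (not isolated)
Conditions: 5 (1.5 equiv), NCS, DMF, rt; then 11, KHCO3, EtOAc, rt
Reagents that add atoms: none
Why: NCS chlorinates the oxime carbon to 12, and solid KHCO3 removes HCl slowly so that nitrile oxide 13 stays at a low stationary concentration, which curbs its dimerisation. 13 adds across C3=C4 of 11 in a concerted, suprafacial Huisgen 1,3-dipolar cycloaddition; the closest known reaction type is the addition of nitrile oxides to 5-substituted furan-2(5H)-ones and cyclic enones. The isoxazoline ring closes in this single [3+2] event, both new bonds (C1'–C3 and O–C4) forming on one face, hence the cis ring fusion. Regiochemistry is the one selectivity the step needs: the oxygen terminus bonds to the electrophilic β-carbon C4 and the carbon terminus to C3, the usual sense for β-substituted enoates and butenolides, reinforced here because the chain-bearing carbon terminus stays away from the C5 substituent. The new stereocentres C3a and C6a are set by approach anti to the silyloxymethyl group, but both become trigonal in steps 8 and 9, so a syn adduct would serve equally. C5 is not a reacting centre, and the only base present is too weak to deprotonate it.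

Step 8
Reactants: 14 (3aS,6S,6aR)-6-({[tert-butyl(diphenyl)silyl]oxy}methyl)-3-(12-methyltridecyl)-3a,6a-dihydrofuro[3,4-d]isoxazol-4(6H)-one
Product: 16 (3R,4R,5S)-5-({[tert-butyl(diphenyl)silyl]oxy}methyl)-4-hydroxy-3-(13-methyltetradecanoyl)dihydrofuran-2(3H)-one, via hydroxy imine 15 (not isolated)
Conditions: Raney Ni, H2 (1 atm), B(OH)3, MeOH/H2O 5:1, rt; cold dilute aq. HCl work-up
Reagents that add atoms: water, SMILES O
Why: Hydrogenolysis of the weak N–O bond of the isoxazoline gives β-hydroxy imine 15, which the buffered aqueous medium hydrolyses to the ketone before the C=N bond can be reduced; lactone, silyl ether and C5 are inert, and the crude product is carried on cold to limit loss of water.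

Step 9
Reactants: 16 (3R,4R,5S)-5-({[tert-butyl(diphenyl)silyl]oxy}methyl)-4-hydroxy-3-(13-methyltetradecanoyl)dihydrofuran-2(3H)-one
Product: 17 (5S)-5-({[tert-butyl(diphenyl)silyl]oxy}methyl)-4-hydroxy-3-(13-methyltetradecanoyl)furan-2(5H)-one
Conditions: IBX, EtOAc, 75 °C
Reagents that add atoms: none
Why: IBX oxidation of a β-hydroxy ketone to the β-diketone under neutral, base-free conditions; the product enolises at once to the chelated 3-acyltetronic acid, which erases C3 and C4 and leaves C5 untouched.

Step 10
Reactants: 17 (5S)-5-({[tert-butyl(diphenyl)silyl]oxy}methyl)-4-hydroxy-3-(13-methyltetradecanoyl)furan-2(5H)-one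
Product: 18 (5S)-4-hydroxy-5-(hydroxymethyl)-3-(13-methyltetradecanoyl)furan-2(5H)-one
Conditions: HF·pyridine, THF, 0 °C to rt
Reagents that add atoms: none
Why: Fluoride-driven cleavage of the Si–O bond in acidic medium, where the tricarbonyl stays protonated and C5–H is not at risk.

## Compound list

1 | 11-bromoundecan-1-ol | OCCCCCCCCCCCBr | starting material
2 | isobutylmagnesium bromide | CC(C)C[Mg]Br | starting material
3 | 13-methyltetradecan-1-ol | CC(C)CCCCCCCCCCCCO | intermediate
4 | 13-methyltetradecanal | CC(C)CCCCCCCCCCCC=O | intermediate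
5 | 13-methyltetradecanal oxime (E/Z mixture) | CC(C)CCCCCCCCCCCC=NO | intermediate
6 | methyl (4S)-2,2-dimethyl-1,3-dioxolane-4-carboxylate | COC(=O)[C@@H]1COC(C)(C)O1 | starting material
7 | methyl (triphenylphosphoranylidene)acetate | COC(=O)C=P(c1ccccc1)(c1ccccc1)c1ccccc1 | starting material
8 | (4S)-2,2-dimethyl-1,3-dioxolane-4-carbaldehyde (formed in the flask) | O=C[C@@H]1COC(C)(C)O1 | intermediate
9 | methyl (2Z)-3-[(4R)-2,2-dimethyl-1,3-dioxolan-4-yl]prop-2-enoate | COC(=O)/C=C\[C@@H]1COC(C)(C)O1 | intermediate
10 | (5R)-5-(hydroxymethyl)furan-2(5H)-one | O=C1C=C[C@H](CO)O1 | intermediate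
11 | (5R)-5-({[tert-butyl(diphenyl)silyl]oxy}methyl)furan-2(5H)-one | O=C1C=C[C@H](CO[Si](c2ccccc2)(c2ccccc2)C(C)(C)C)O1 | intermediate
12 | N-hydroxy-13-methyltetradecanimidoyl chloride (formed in the flask) | CC(C)CCCCCCCCCCCC(Cl)=NO | intermediate
13 | 13-methyltetradecanenitrile oxide (formed in the flask) | CC(C)CCCCCCCCCCCC#[N+][O-] | intermediate
14 | (3aS,6S,6aR)-6-({[tert-butyl(diphenyl)silyl]oxy}methyl)-3-(12-methyltridecyl)-3a,6a-dihydrofuro[3,4-d]isoxazol-4(6H)-one | O=C1O[C@@H](CO[Si](c3ccccc3)(c3ccccc3)C(C)(C)C)[C@@H]2ON=C(CCCCCCCCCCCC(C)C)[C@H]12 | intermediate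
15 | (3S,4R,5S)-5-({[tert-butyl(diphenyl)silyl]oxy}methyl)-4-hydroxy-3-(1-imino-13-methyltetradecyl)dihydrofuran-2(3H)-one (formed in the flask) | O=C1O[C@@H](CO[Si](c3ccccc3)(c3ccccc3)C(C)(C)C)[C@H](O)[C@@H]1C(=N)CCCCCCCCCCCC(C)C | intermediate
16 | (3R,4R,5S)-5-({[tert-butyl(diphenyl)silyl]oxy}methyl)-4-hydroxy-3-(13-methyltetradecanoyl)dihydrofuran-2(3H)-one | O=C1O[C@@H](CO[Si](c3ccccc3)(c3ccccc3)C(C)(C)C)[C@H](O)[C@@H]1C(=O)CCCCCCCCCCCC(C)C | intermediate
17 | (5S)-5-({[tert-butyl(diphenyl)silyl]oxy}methyl)-4-hydroxy-3-(13-methyltetradecanoyl)furan-2(5H)-one | CC(C)CCCCCCCCCCCC(=O)C1=C(O)[C@H](CO[Si](c2ccccc2)(c2ccccc2)C(C)(C)C)OC1=O | intermediate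
18 | (5S)-4-hydroxy-5-(hydroxymethyl)-3-(13-methyltetradecanoyl)furan-2(5H)-one | CC(C)CCCCCCCCCCCC(=O)C1=C(O)[C@H](CO)OC1=O | target

## Step count and risks

Total: 10 steps. Longest linear sequence: 7 steps (steps 4, 5, 6, 7, 8, 9, 10 from 6; the chain branch, steps 1, 2, 3 and then 7 to 10, is equally long).

Step 7 (key step). Two things are most likely to go wrong. The dipole may add in the reverse sense, oxygen terminus to C3. The aliphatic nitrile oxide may also dimerise faster than it adds to the only moderately reactive butenolide. Fallback, from 11 and 4, returning at 17: the oxygen and the acyl carbon are introduced one after the other by enolate chemistry. Conjugate borylation of 11 with B2pin2 (CuCl as a monovalent copper source, Xantphos, NaOt-Bu cat., MeOH, THF) should give the trans β-boryl lactone F1. NaBO3·4H2O then gives (4R,5S)-β-hydroxy lactone F2. Double deprotonation with LiN(i-Pr)2 at −78 °C and aldol addition to aldehyde 4 (Fráter–Seebach type dianion) gives the diol F3 as a mixture at C3 and C1'. Excess IBX oxidises both carbinols to 17.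

Step 8. The hydroxy imine may tautomerise to a lactone-conjugated enamine that resists hydrolysis in the weakly acidic buffer. Once hydrolysed, the α-acyl-β-hydroxy lactone may lose water through its doubly activated C3–H. Over-reduction of the C=N bond is a lesser concern. Fallback, from 14, returning at 17: the nitrogen is kept through the oxidation, so that no acidic C3–H is present. Hydrogenolysis without acid (Raney Ni, H2, MeOH) should stop at the β-hydroxy enamino lactone F4. Dess–Martin periodinane (NaHCO3, CH2Cl2) gives the enaminodione F5. Hydrolysis with 2 M HCl in THF at 50 °C gives 17.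

Step 9. Thermal dehydration of 16 may compete with its oxidation. The tricarbonyl product may also be oxidised further at C3. Fallback, from 14, returning at 17: the oxidation is moved to the heterocycle. Dehydrogenation of the isoxazoline (MnO2, toluene, 80 °C) gives the aromatic isoxazole F6. Reductive N–O opening with Mo(CO)6 in MeCN/H2O at 80 °C leads to the enaminodione F5 already described under step 8. Acid hydrolysis as above gives 17.

## Further compounds

F1 | step 7 | (4R,5R)-5-({[tert-butyl(diphenyl)silyl]oxy}methyl)-4-(4,4,5,5-tetramethyl-1,3,2-dioxaborolan-2-yl)dihydrofuran-2(3H)-one | O=C1C[C@@H](B2OC(C)(C)C(C)(C)O2)[C@H](CO[Si](c3ccccc3)(c3ccccc3)C(C)(C)C)O1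
F2 | step 7 | (4R,5S)-5-({[tert-butyl(diphenyl)silyl]oxy}methyl)-4-hydroxydihydrofuran-2(3H)-one | O=C1C[C@@H](O)[C@H](CO[Si](c3ccccc3)(c3ccccc3)C(C)(C)C)O1
F3 | step 7 | (4R,5S)-5-({[tert-butyl(diphenyl)silyl]oxy}methyl)-4-hydroxy-3-(1-hydroxy-13-methyltetradecyl)dihydrofuran-2(3H)-one (mixture at C3 and C1') | O=C1C(C(O)CCCCCCCCCCCC(C)C)[C@@H](O)[C@H](CO[Si](c3ccccc3)(c3ccccc3)C(C)(C)C)O1
F4 | step 8 | (3Z,4R,5S)-3-(1-amino-13-methyltetradecylidene)-5-({[tert-butyl(diphenyl)silyl]oxy}methyl)-4-hydroxydihydrofuran-2(3H)-one | N/C(CCCCCCCCCCCC(C)C)=C1\C(=O)O[C@@H](CO[Si](c2ccccc2)(c2ccccc2)C(C)(C)C)[C@@H]1O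
F5 | step 8 | (5S)-3-(1-amino-13-methyltetradecylidene)-5-({[tert-butyl(diphenyl)silyl]oxy}methyl)furan-2,4(3H,5H)-dione | N/C(CCCCCCCCCCCC(C)C)=C1\C(=O)O[C@@H](CO[Si](c2ccccc2)(c2ccccc2)C(C)(C)C)C1=O
F6 | step 9 | (6S)-6-({[tert-butyl(diphenyl)silyl]oxy}methyl)-3-(12-methyltridecyl)furo[3,4-d]isoxazol-4(6H)-one | O=C1O[C@@H](CO[Si](c3ccccc3)(c3ccccc3)C(C)(C)C)c2onc(CCCCCCCCCCCC(C)C)c12
A1 | alternative 1 | methyl (2S)-3-{[tert-butyl(diphenyl)silyl]oxy}-2-hydroxypropanoate | COC(=O)[C@@H](O)CO[Si](c1ccccc1)(c1ccccc1)C(C)(C)C
A2 | alternative 1 | 5-(1-hydroxy-13-methyltetradecylidene)-2,2-dimethyl-1,3-dioxane-4,6-dione | CC(C)CCCCCCCCCCCC(O)=C1C(=O)OC(C)(C)OC1=O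
A3 | alternative 1 | (2S)-3-{[tert-butyl(diphenyl)silyl]oxy}-1-methoxy-1-oxopropan-2-yl 15-methyl-3-oxohexadecanoate | CC(C)CCCCCCCCCCCC(=O)CC(=O)O[C@@H](CO[Si](c1ccccc1)(c1ccccc1)C(C)(C)C)C(=O)OC
A4 | alternative 2 | (5S)-5-({[tert-butyl(diphenyl)silyl]oxy}methyl)-4-hydroxyfuran-2(5H)-one | O=C1C=C(O)[C@H](CO[Si](c2ccccc2)(c2ccccc2)C(C)(C)C)O1
A5 | alternative 2 | 13-methyltetradecanoic acid | CC(C)CCCCCCCCCCCC(=O)O
A6 | alternative 2 | (2S)-2-({[tert-butyl(diphenyl)silyl]oxy}methyl)-5-oxo-2,5-dihydrofuran-3-yl 13-methyltetradecanoate | O=C1C=C(OC(=O)CCCCCCCCCCCC(C)C)[C@H](CO[Si](c2ccccc2)(c2ccccc2)C(C)(C)C)O1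
A7 | alternative 3 | ethyl 15-methyl-3-oxohexadecanoate | CCOC(=O)CC(=O)CCCCCCCCCCCC(C)C
A8 | alternative 3 | (R)-benzyl glycidyl ether | C1O[C@H]1COCc2ccccc2
A9 | alternative 3 | (5R)-5-(benzyloxymethyl)-3-(13-methyltetradecanoyl)dihydrofuran-2(3H)-one (mixture at C3) | CC(C)CCCCCCCCCCCC(=O)C1C[C@H](COCc2ccccc2)OC1=O
A10 | alternative 3 | (5R)-5-(benzyloxymethyl)-3-(13-methyltetradecanoyl)furan-2(5H)-one | CC(C)CCCCCCCCCCCC(=O)C1=C[C@H](COCc2ccccc2)OC1=O
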